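**Plan**

- Retrosynthesis: the allylic ether bond C8–O of the 2,5-dihydrofuran (ring O–C5–C6=C7–C8, fused to the cyclohexane at C5–C6) is cut first. That ring is a C5–C6 oxirane whose oxygen has moved across the C6–C7–C8 allyl unit, so the precursor is the 5,6-epoxide (a vinyl oxirane with a 7E alkene); the polyene on C6 is what lets the C6–O bond ionise. Next the oxirane oxygen is removed (C5=C6 alkene), then C6–C7 is cut (cyclohexenyl triflate + alkenylboronate), then C7=C8 (symmetrical C20 dialdehyde crocetindial).
- Forward: the ring fragment (3 steps from ketoisophorone) and the chain fragment (1 step from crocetindial) are joined at C6–C7; desilylation, hydroxyl-directed epoxidation and, last, expansion of the oxirane to the dihydrofuran.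
- Stereochemistry: C3 from catalytic asymmetric transfer hydrogenation; C5 from syn delivery of the epoxide oxygen by the C3 hydroxyl; C8 from suprafacial migration of that oxygen in the ring expansion; chain geometry from all-E crocetindial and an E-selective olefination.

Key step: step 8

Remark: carotenoid numbering is used (ring C1–C6, chain C7–C15 and C15'–C8'), and all-E crocetindial is taken as a catalogue compound.

**Route**

Step 1
Reactants: 1 ketoisophorone (2,6,6-trimethylcyclohex-2-ene-1,4-dione)
Product: 2 (R)-4-hydroxy-2,6,6-trimethylcyclohex-2-en-1-one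
Conditions: RuCl[(R,R)-TsDPEN](p-cymene) (0.5 mol %), KOt-Bu (1 mol %), i-PrOH, 20 °C
Reagents that add atoms: none
Why: Noyori–Ikariya asymmetric transfer hydrogenation should reduce only the less hindered C4 carbonyl (C1 is flanked by the gem-dimethyl carbon and the methyl-bearing alkene carbon), and with the alkene taking the place of the aryl group of an aryl ketone in the CH/π-organised transition state the (R,R)-ligand is expected to give the 4R alcohol, which becomes C3 of the target (the mirror-image catalyst is at hand should the sense prove opposite).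

Step 2
Reactants: 2 (R)-4-hydroxy-2,6,6-trimethylcyclohex-2-en-1-one
Product: 3 (R)-4-[(tert-butyldimethylsilyl)oxy]-2,6,6-trimethylcyclohex-2-en-1-one
Conditions: TBSCl, imidazole, DMF, 20 °C
Reagents that add atoms: tert-butyldimethylsilyl chloride, CC(C)(C)[Si](C)(C)Cl
Why: Standard silylation of a secondary alcohol, needed because the next step forms an enolate and uses a triflating agent that a free hydroxyl would consume.

Step 3
Reactants: 3 (R)-4-[(tert-butyldimethylsilyl)oxy]-2,6,6-trimethylcyclohex-2-en-1-one
Product: 5 (S)-4-[(tert-butyldimethylsilyl)oxy]-2,6,6-trimethylcyclohex-1-en-1-yl trifluoromethanesulfonate, via lithium enolate 4 (not isolated)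
Conditions: LiBH(s-Bu)3 (1.1 equiv), THF, −78 °C; then PhNTf2 (1.2 equiv), −78 to 0 °C
Reagents that add atoms: N-phenylbis(trifluoromethanesulfonimide), FC(F)(F)S(=O)(=O)N(c1ccccc1)S(=O)(=O)C(F)(F)F
Why: Conjugate reduction of the β-unsubstituted enone by the bulky borohydride (1,2-attack is blocked by the flanking gem-dimethyl and methyl groups) gives one regiodefined tetrasubstituted enolate, which is O-triflated in the same flask, and the silyloxy stereocentre is not touched (its descriptor changes from R to S only because the ring priorities change).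

Step 4
Reactants: 6 all-E crocetindial ((2E,4E,6E,8E,10E,12E,14E)-2,6,11,15-tetramethylhexadeca-2,4,6,8,10,12,14-heptaenedial, 3 equiv)
Product: 8 (2E,4E,6E,8E,10E,12E,14E,16E)-2,6,11,15-tetramethyl-17-(4,4,5,5-tetramethyl-1,3,2-dioxaborolan-2-yl)heptadeca-2,4,6,8,10,12,14,16-octaenal, via lithium alkoxide adduct 7 (not isolated)
Conditions: CH2(Bpin)2 (1 equiv), LiTMP (1 equiv), THF, 0 °C; added to 6 in THF, −78 °C to 20 °C, dark, Ar; excess 6 recovered
Reagents that add atoms: bis[(pinacolato)boryl]methane, CC1(C)OB(CB2OC(C)(C)C(C)(C)O2)OC1(C)C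
Why: Boron-Wittig olefination, in which the lithiated geminal bis(boronate) adds 1,2 to one formyl group and syn-elimination of LiOBpin from the adduct gives the (E)-alkenylboronate (the new C7=C8 bond); the symmetry of 6 makes both aldehydes equivalent and its excess should hold the reaction at mono-olefination.

Step 5
Reactants: 5 (S)-4-[(tert-butyldimethylsilyl)oxy]-2,6,6-trimethylcyclohex-1-en-1-yl trifluoromethanesulfonate; 8 the alkenylboronate aldehyde of step 4
Product: 9 (3S)-3-[(tert-butyldimethylsilyl)oxy]-8'-apo-β-caroten-8'-al (all-E)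
Conditions: Pd(OAc)2 (5 mol %), SPhos (10 mol %), K3PO4 (3 equiv), THF/H2O 10:1, 40 °C, Ar, dark
Reagents that add atoms: none
Why: Suzuki–Miyaura sp2–sp2 coupling of a cyclohexenyl triflate with an (E)-alkenylboronate, a union known for 2,6,6-trimethylcyclohexenyl triflates in retinoid work, should form C6–C7 with retention of both alkene geometries, the bulky electron-rich biarylphosphine being chosen for the hindered tetrasubstituted triflate.

Step 6
Reactants: 9 (3S)-3-[(tert-butyldimethylsilyl)oxy]-8'-apo-β-caroten-8'-al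
Product: 10 (3S)-3-hydroxy-8'-apo-β-caroten-8'-al (all-E; the enantiomer of β-citraurin)
Conditions: Bu4NF (1.5 equiv), AcOH (1.5 equiv), THF, 0 to 20 °C, dark
Reagents that add atoms: none
Why: Fluoride-induced desilylation frees the C3 hydroxyl needed to direct the epoxidation, and the acetic acid buffer keeps the medium from becoming basic enough to harm the polyenal.

Step 7
Reactants: 10 (3S)-3-hydroxy-8'-apo-β-caroten-8'-al
Product: 11 (3R,5R,6S)-5,6-epoxy-3-hydroxy-5,6-dihydro-8'-apo-β-caroten-8'-al (all-E; epoxide oxygen cis to the C3 hydroxyl)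
Conditions: mCPBA (1.05 equiv), solid NaHCO3 buffer, CH2Cl2, −20 °C, dark; chromatography on base-washed silica
Reagents that add atoms: 3-chloroperoxybenzoic acid, OOC(=O)c1cccc(Cl)c1
Why: Prilezhaev epoxidation is expected to pick the tetrasubstituted C5=C6 bond, which is twisted out of conjugation while the chain is deactivated by the aldehyde, and the C3 hydroxyl, hydrogen-bonded to the peracid in the half-chair whose opposite face carries the pseudoaxial C1 methyl, should deliver the oxygen syn to itself and so set 5R,6S.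

Step 8
Reactants: 11 (3R,5R,6S)-5,6-epoxy-3-hydroxy-5,6-dihydro-8'-apo-β-caroten-8'-al
Product: 13 (3R,5R,8R)-5,8-epoxy-3-hydroxy-5,8-dihydro-8'-apo-β-caroten-8'-al (the target), via hydroxy polyenyl cation 12 (not isolated)
Conditions: HCl (0.05 equiv, dilute solution in Et2O), CH2Cl2/Et2O, −20 to 0 °C, dark, Ar; NaHCO3 quench; chromatography, recovered 8S epimer returned to the same conditions
Reagents that add atoms: none
Why: Protonation of the oxirane oxygen and heterolysis of its C6–O bond (the one vinylogous to C7=C8 and the polyene) gives the C5-hydroxy polyenyl cation 12, whose C5 oxygen recloses on C8, so that the three-membered C5–C6–O ring grows by two atoms into the O–C5–C6=C7–C8 2,5-dihydrofuran. The closest known reaction type is the acid-catalysed 5,6-epoxide to 5,8-furanoid oxide rearrangement of epoxy carotenoids and 5,6-epoxy retinoids, a vinyl oxirane to 2,5-dihydrofuran ring expansion. The ring closes in a formally 5-endo mode by attack of the hydroxyl on the terminus of the allyl cation, which the s-cis C5–C6–C7–C8 arrangement makes possible. C5 keeps its R configuration because the C5–O bond is never broken, and C8 is set by suprafacial 1,3-transfer of the oxygen, which leaves C6 and arrives at C8 on the same face of the 7E allyl unit and thereby places the chain cis to C4 and trans to the C5 methyl (8R). The step needs C6–O over C5–O cleavage, which the polyene on C6 secures, and the 8R over the 8S face, which holds only while the ion pair is short-lived (low polarity, low temperature, trace acid). The 8S epimer is therefore expected as a by-product, to be separated by chromatography and re-equilibrated with the same acid.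

**Compound list**

1 | ketoisophorone (2,6,6-trimethylcyclohex-2-ene-1,4-dione) | CC1=CC(=O)CC(C)(C)C1=O | starting material
2 | (R)-4-hydroxy-2,6,6-trimethylcyclohex-2-en-1-one | CC1=C[C@H](O)CC(C)(C)C1=O | intermediate
3 | (R)-4-[(tert-butyldimethylsilyl)oxy]-2,6,6-trimethylcyclohex-2-en-1-one | CC1=C[C@H](O[Si](C)(C)C(C)(C)C)CC(C)(C)C1=O | intermediate
4 | lithium (S)-4-[(tert-butyldimethylsilyl)oxy]-2,6,6-trimethylcyclohex-1-en-1-olate | CC1=C(O[Li])C(C)(C)C[C@@H](O[Si](C)(C)C(C)(C)C)C1 | intermediate
5 | (S)-4-[(tert-butyldimethylsilyl)oxy]-2,6,6-trimethylcyclohex-1-en-1-yl trifluoromethanesulfonate | CC1=C(OS(=O)(=O)C(F)(F)F)C(C)(C)C[C@@H](O[Si](C)(C)C(C)(C)C)C1 | intermediate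
6 | all-E crocetindial ((2E,4E,6E,8E,10E,12E,14E)-2,6,11,15-tetramethylhexadeca-2,4,6,8,10,12,14-heptaenedial) | O=C/C(C)=C/C=C/C(C)=C/C=C/C=C(C)/C=C/C=C(C)/C=O | starting material
7 | lithium (3E,5E,7E,9E,11E,13E,15E)-3,7,12,16-tetramethyl-17-oxo-1,1-bis(4,4,5,5-tetramethyl-1,3,2-dioxaborolan-2-yl)heptadeca-3,5,7,9,11,13,15-heptaen-2-olate (carbinol centre unspecified) | [Li]OC(C(B1OC(C)(C)C(C)(C)O1)B1OC(C)(C)C(C)(C)O1)/C(C)=C/C=C/C(C)=C/C=C/C=C(C)/C=C/C=C(C)/C=O | intermediate
8 | (2E,4E,6E,8E,10E,12E,14E,16E)-2,6,11,15-tetramethyl-17-(4,4,5,5-tetramethyl-1,3,2-dioxaborolan-2-yl)heptadeca-2,4,6,8,10,12,14,16-octaenal | CC1(C)OB(/C=C/C(C)=C/C=C/C(C)=C/C=C/C=C(C)/C=C/C=C(C)/C=O)OC1(C)C | intermediate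
9 | (3S)-3-[(tert-butyldimethylsilyl)oxy]-8'-apo-β-caroten-8'-al (all-E) | CC1=C(/C=C/C(C)=C/C=C/C(C)=C/C=C/C=C(C)/C=C/C=C(C)/C=O)C(C)(C)C[C@@H](O[Si](C)(C)C(C)(C)C)C1 | intermediate
10 | (3S)-3-hydroxy-8'-apo-β-caroten-8'-al (all-E) | CC1=C(/C=C/C(C)=C/C=C/C(C)=C/C=C/C=C(C)/C=C/C=C(C)/C=O)C(C)(C)C[C@@H](O)C1 | intermediate
11 | (3R,5R,6S)-5,6-epoxy-3-hydroxy-5,6-dihydro-8'-apo-β-caroten-8'-al (all-E) | C\C(C=O)=C/C=C/C(C)=C/C=C/C=C(C)/C=C/C=C(C)/C=C/[C@@]12O[C@]1(C)C[C@H](O)CC2(C)C | intermediate
12 | (3R,5R)-3,5-dihydroxy polyenyl cation from C6–O heterolysis of 11 (drawn with the charge on C6, chloride as counter-ion) | C\C(C=O)=C/C=C/C(C)=C/C=C/C=C(C)/C=C/C=C(C)/C=C/[C+]1C(C)(C)C[C@@H](O)C[C@@]1(C)O | intermediate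
13 | (3R,5R,8R)-5,8-epoxy-3-hydroxy-5,8-dihydro-8'-apo-β-caroten-8'-al (CNP0118413.1) | C\C(C=O)=C/C=C/C(C)=C/C=C/C=C(C)/C=C/C=C(\C)[C@H]1C=C2C(C)(C)C[C@@H](O)C[C@@]2(C)O1 | target

**Summary**

Total step count: 8. Longest linear sequence: 7 steps (steps 1, 2, 3, 5, 6, 7, 8 from ketoisophorone); step 4 is the one-step side branch from crocetindial.

Steps most likely to fail:

1. Step 8. The terminal aldehyde makes the polyene electron-poor, so ionisation of the C6–O bond may be slow; the acid strength and time then needed would let the cation rotate about C7–C8 (loss of facial control at C8) and isomerise chain double bonds. The fallback runs the ring expansion at a lower oxidation level of C8'. It sets out from 11: NaBH4 in THF/MeOH at 0 °C should reduce only the aldehyde to (3R,5R,6S)-5,6-epoxy-5,6-dihydro-8'-apo-β-carotene-3,8'-diol F1. Without the acceptor the cation should form with pyridinium p-toluenesulfonate or a trace of HCl in Et2O at −40 °C, giving after chromatographic removal of the 8S epimer (3R,5R,8R)-5,8-epoxy-5,8-dihydro-8'-apo-β-carotene-3,8'-diol F2. MnO2 in CH2Cl2 at 20 °C should oxidise only the primary allylic alcohol, and the route is rejoined at 13.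

2. Step 7. The peracid may show poor face selectivity at C5=C6 (anti epoxide) or may also attack chain double bonds. The fallback replaces the intermolecular peracid by oxygen delivery from a metal alkoxide. It sets out from 10: VO(acac)2 (5 mol %) and t-BuOOH in toluene at 0 °C bind the C3 hydroxyl as a pentavalent vanadium alkoxide that carries the alkyl peroxide, so oxygen can reach only the syn face of the nearby C5=C6 bond, while the chain, which has no hydroxyl, should stay untouched. The route is rejoined at 11 and no new compound is made.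

3. Step 5. Oxidative addition and transmetalation at the tetrasubstituted, doubly flanked triflate may be slow, with protodeboronation and geometric scrambling of the polyenylboronate competing. The fallback forms C7=C8 by a Wittig reaction instead of C6–C7 by cross-coupling. It sets out from 5: carbonylation (Pd(OAc)2, 1,3-bis(diphenylphosphino)propane, CO at 1 atm, MeOH, Et3N, DMF, 60 °C) should give methyl (S)-4-[(tert-butyldimethylsilyl)oxy]-2,6,6-trimethylcyclohex-1-ene-1-carboxylate F3. Reduction with i-Bu2AlH in CH2Cl2 at −78 °C should give [(S)-4-[(tert-butyldimethylsilyl)oxy]-2,6,6-trimethylcyclohex-1-en-1-yl]methanol F4. PPh3·HBr in MeOH at 20 °C should convert the allylic alcohol into the phosphonium salt and cleave the silyl ether, giving {[(S)-4-hydroxy-2,6,6-trimethylcyclohex-1-en-1-yl]methyl}triphenylphosphonium bromide F5. Its ylide (NaOMe, CH2Cl2/MeOH) with excess crocetindial 6, followed by thermal isomerisation of the 7Z part in refluxing heptane, rejoins the route at 10.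

Further compounds
F1 | step 8 | (3R,5R,6S)-5,6-epoxy-5,6-dihydro-8'-apo-β-carotene-3,8'-diol | C\C(CO)=C/C=C/C(C)=C/C=C/C=C(C)/C=C/C=C(C)/C=C/[C@@]12O[C@]1(C)C[C@H](O)CC2(C)C
F2 | step 8 | (3R,5R,8R)-5,8-epoxy-5,8-dihydro-8'-apo-β-carotene-3,8'-diol | C\C(CO)=C/C=C/C(C)=C/C=C/C=C(C)/C=C/C=C(\C)[C@H]1C=C2C(C)(C)C[C@@H](O)C[C@@]2(C)O1
F0 | step 7 | none | none
F3 | step 5 | methyl (S)-4-[(tert-butyldimethylsilyl)oxy]-2,6,6-trimethylcyclohex-1-ene-1-carboxylate | COC(=O)C1=C(C)C[C@H](O[Si](C)(C)C(C)(C)C)CC1(C)C
F4 | step 5 | [(S)-4-[(tert-butyldimethylsilyl)oxy]-2,6,6-trimethylcyclohex-1-en-1-yl]methanol | OCC1=C(C)C[C@H](O[Si](C)(C)C(C)(C)C)CC1(C)C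
F5 | step 5 | {[(S)-4-hydroxy-2,6,6-trimethylcyclohex-1-en-1-yl]methyl}triphenylphosphonium bromide | [Br-].O[C@H]1CC(C)=C(C[P+](c2ccccc2)(c2ccccc2)c2ccccc2)C(C)(C)C1
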